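**Retrosynthetic overview**
- The target comes from one reductive unmasking (C–S, benzylic C–OH, O–Bn, after fluoride removes O–Si) of a ring A arene. That arene carries a 2-(3-methoxybenzyl)-1,3-dithian-2-yl group at C1 and an aryl carbinol at C2.
- Key disconnection: the ring A C1–C(bridge) bond. A lithiated dithiane (masked acyl anion of 3-methoxyphenylacetaldehyde) attacks the former C–Cl carbon of a 3-methoxy-5-silyloxyaryne.
- In the same flask, the C2 aryllithium left by that addition is trapped by 4-(benzyloxy)benzaldehyde, which installs the diarylmethane carbon.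
- The aryne comes from 3-chloro-5-methoxyphenol, so the OMe/OH pattern is bought in and a TIPS group steers the lithiation. The dithiane comes from 1,3-dithiane and 3-methoxybenzyl chloride.
- No ring is built. Rings A, B and C are purchased benzene rings, and the purchased dithiane ring is destroyed in the last step.

Assumption: the target SMILES has no stereocentre and no stereogenic double bond, so the compound is achiral and there is no enantiomer to select. The one stereocentre that appears on the way is formed racemic and is removed in the last step.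

**Step 1**
Reactants: 1 1,3-dithiane; 2 3-methoxybenzyl chloride
Product: 4 2-(3-methoxybenzyl)-1,3-dithiane, via 2-lithio-1,3-dithiane 3 (not isolated)
Conditions: n-BuLi (1.05 equiv), THF, −30 °C, 2 h; then 2, −78 °C → rt
Reagents that add atoms: none
Why: Corey–Seebach alkylation, in which the sulfur-stabilised carbanion displaces a reactive primary benzylic chloride by SN2 and no stereocentre is formed.

**Step 2**
Reactants: 5 3-chloro-5-methoxyphenol
Product: 6 (3-chloro-5-methoxyphenoxy)triisopropylsilane
Conditions: TIPSCl, imidazole, DMF, rt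
Reagents that add atoms: triisopropylsilyl chloride (TIPSCl), CC(C)[Si](Cl)(C(C)C)C(C)C
Why: Imidazole-promoted O-silylation of a phenol; the bulky, weakly coordinating OTIPS group survives alkyllithiums and shields both of its ortho positions from metalation.

**Step 3 (key step)**
Reactants: 4 2-(3-methoxybenzyl)-1,3-dithiane; 6 (3-chloro-5-methoxyphenoxy)triisopropylsilane; 7 4-(benzyloxy)benzaldehyde
Product: 13 [4-(benzyloxy)phenyl]{2-methoxy-6-[2-(3-methoxybenzyl)-1,3-dithian-2-yl]-4-[(triisopropylsilyl)oxy]phenyl}methanol (racemic), via lithiated dithiane 8 (not isolated), via ortho-lithiated chloroarene 9 (not isolated), via aryne 10 (not isolated), via aryllithium 11 (not isolated), via lithium alkoxide 12 (not isolated)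
Conditions: flask A: 4 (2 equiv), n-BuLi, THF, −30 °C; flask B: 6, s-BuLi (1.05 equiv), THF, −78 °C, 1.5 h; cold B added slowly to A at −20 °C; recool, 7 (2.5 equiv), −78 → −20 °C; aq NH4Cl
Reagents that add atoms: none
Why: Proposed new method: s-BuLi metalates 6 only between Cl and OMe, and on entering the warmer flask 9 loses LiCl to give the 3-alkoxyaryne 10, which carbon nucleophiles attack at the carbon remote from OMe, so the acyl-anion equivalent 8 bonds to the former C–Cl carbon and leaves the OMe-chelated aryllithium 11, which has no proton source in the amine-free medium and adds to aldehyde 7 (the new carbinol centre forms racemic and is erased in step 4); the closest known reaction type is the three-component aryne coupling in which a Grignard or organolithium reagent carbometalates a 3-methoxyaryne made from an ortho-lithiated haloarene and the aryl-metal is then trapped by an aldehyde, extended here to a Corey–Seebach 2-lithio-1,3-dithiane as nucleophile.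

**Step 4**
Reactants: 13 [4-(benzyloxy)phenyl]{2-methoxy-6-[2-(3-methoxybenzyl)-1,3-dithian-2-yl]-4-[(triisopropylsilyl)oxy]phenyl}methanol (racemic)
Product: 15 4-(4-hydroxybenzyl)-3-methoxy-5-[2-(3-methoxyphenyl)ethyl]phenol (target), via free phenol 14 (not isolated)
Conditions: TBAF, AcOH, THF, rt; then dilute with EtOH, Raney Ni (W-2, large excess), H2 (1 atm), reflux
Reagents that add atoms: none
Why: Fluoride desilylation followed by Mozingo reduction, in which Raney Ni cleaves all four C–S bonds and also hydrogenolyses the O-benzyl ether and the doubly benzylic carbinol, whose C–O bond is weakened by the freed para-hydroxy and the ortho-methoxy groups, so the only stereocentre disappears and the achiral target results.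

**Compound list**
1 | 1,3-dithiane | C1CSCSC1 | starting material
2 | 3-methoxybenzyl chloride | COc1cccc(CCl)c1 | starting material
3 | 2-lithio-1,3-dithiane | [Li]C1SCCCS1 | intermediate
4 | 2-(3-methoxybenzyl)-1,3-dithiane | COc1cccc(CC2SCCCS2)c1 | intermediate
5 | 3-chloro-5-methoxyphenol | COc1cc(O)cc(Cl)c1 | starting material
6 | (3-chloro-5-methoxyphenoxy)triisopropylsilane | COc1cc(Cl)cc(O[Si](C(C)C)(C(C)C)C(C)C)c1 | intermediate
7 | 4-(benzyloxy)benzaldehyde | O=Cc1ccc(OCc2ccccc2)cc1 | starting material
8 | 2-lithio-2-(3-methoxybenzyl)-1,3-dithiane | [Li]C1(Cc2cccc(OC)c2)SCCCS1 | intermediate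
9 | [2-chloro-6-methoxy-4-(triisopropylsilyloxy)phenyl]lithium | COc1cc(O[Si](C(C)C)(C(C)C)C(C)C)cc(Cl)c1[Li] | intermediate
10 | 3-methoxy-5-(triisopropylsilyloxy)benzyne (triple bond next to the OMe-bearing carbon) | COC1=CC(O[Si](C(C)C)(C(C)C)C(C)C)=CC#C1 | intermediate
11 | {2-methoxy-6-[2-(3-methoxybenzyl)-1,3-dithian-2-yl]-4-(triisopropylsilyloxy)phenyl}lithium | COc1cc(O[Si](C(C)C)(C(C)C)C(C)C)cc(C2(Cc3cccc(OC)c3)SCCCS2)c1[Li] | intermediate
12 | lithium alkoxide of 13 (racemic) | COc1cc(O[Si](C(C)C)(C(C)C)C(C)C)cc(C2(Cc3cccc(OC)c3)SCCCS2)c1C(O[Li])c1ccc(OCc2ccccc2)cc1 | intermediate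
13 | [4-(benzyloxy)phenyl]{2-methoxy-6-[2-(3-methoxybenzyl)-1,3-dithian-2-yl]-4-[(triisopropylsilyl)oxy]phenyl}methanol (racemic) | COc1cc(O[Si](C(C)C)(C(C)C)C(C)C)cc(C2(Cc3cccc(OC)c3)SCCCS2)c1C(O)c1ccc(OCc2ccccc2)cc1 | intermediate
14 | 4-{[4-(benzyloxy)phenyl](hydroxy)methyl}-3-methoxy-5-[2-(3-methoxybenzyl)-1,3-dithian-2-yl]phenol (racemic) | COc1cc(O)cc(C2(Cc3cccc(OC)c3)SCCCS2)c1C(O)c1ccc(OCc2ccccc2)cc1 | intermediate
15 | 4-(4-hydroxybenzyl)-3-methoxy-5-[2-(3-methoxyphenyl)ethyl]phenol (CNP0327395.0, achiral) | COc1cccc(CCc2cc(O)cc(OC)c2Cc2ccc(O)cc2)c1 | target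

**Totals**
- Total step count: 4.
- Longest linear sequence: 3 (step 1 or step 2, then step 3, then step 4).

**Steps most likely to fail**

Step 3 carries the most risk. The hindered tertiary carbanion 8 may lose the race for aryne 10 to 9 or 11. Alternatively, 11 may be quenched by proton transfer from the neighbouring benzylic CH2 before the aldehyde arrives.

The fallback gives up the aryne. It sets out from 6 and comes back to the route at 15.
- 9 is kept at −78 °C, where it holds its chloride, and is quenched directly by 7. This gives [4-(benzyloxy)phenyl][2-chloro-6-methoxy-4-(triisopropylsilyloxy)phenyl]methanol F1.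
- Ionic hydrogenation (Et3SiH, TFA, CH2Cl2, 0 °C) gives {4-[4-(benzyloxy)benzyl]-3-chloro-5-methoxyphenoxy}triisopropylsilane F2.
- The retained C–Cl bond then serves as a cross-coupling handle. A copper-free Sonogashira reaction with commercial 1-ethynyl-3-methoxybenzene (PdCl2(MeCN)2, XPhos, Cs2CO3, MeCN, 90 °C) gives {4-[4-(benzyloxy)benzyl]-3-methoxy-5-[(3-methoxyphenyl)ethynyl]phenoxy}triisopropylsilane F3.
- H2 over Pd/C in EtOAc/EtOH saturates the alkyne and removes the benzyl ether, giving 4-{2-methoxy-6-[2-(3-methoxyphenyl)ethyl]-4-(triisopropylsilyloxy)benzyl}phenol F4.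
- TBAF in THF then gives 15.

Step 4 is second. On sulfur-loaded nickel the crowded carbinol or the benzyl ether may be cleaved only in part, and forcing the reaction risks saturating a phenol ring.

The fallback removes the carbinol oxygen by hydride chemistry instead of hydrogenolysis. It sets out from 14, now isolated after the TBAF stage, and comes back at 15.
- NaBH4 in aqueous NaOH/EtOH at 60 °C is the base-promoted hydride deoxygenation typical of para-hydroxybenzylic alcohols. It gives 4-[4-(benzyloxy)benzyl]-3-methoxy-5-[2-(3-methoxybenzyl)-1,3-dithian-2-yl]phenol F5.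
- Raney Ni in refluxing EtOH then has only the C–S bonds and the O-benzyl ether to cleave, and gives 15.

Step 1 is third. Electron-transfer homocoupling of the benzylic chloride or a second alkylation would contaminate 4, and step 3 needs 4 pure so that it can be metalated exactly.

The fallback turns the polarity of this bond around. It sets out from 2 and comes back at 4.
- Mg in Et2O converts 2 into (3-methoxybenzyl)magnesium chloride F6.
- F6 reacts with triethyl orthoformate (Bodroux–Chichibabin reaction) to give 1-(2,2-diethoxyethyl)-3-methoxybenzene F7.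
- Transthioacetalisation with propane-1,3-dithiol and BF3·OEt2 in CH2Cl2 gives 4.

**Further compounds**
F1 | step 3 | [4-(benzyloxy)phenyl][2-chloro-6-methoxy-4-(triisopropylsilyloxy)phenyl]methanol (racemic) | COc1cc(O[Si](C(C)C)(C(C)C)C(C)C)cc(Cl)c1C(O)c1ccc(OCc2ccccc2)cc1
F2 | step 3 | {4-[4-(benzyloxy)benzyl]-3-chloro-5-methoxyphenoxy}triisopropylsilane | COc1cc(O[Si](C(C)C)(C(C)C)C(C)C)cc(Cl)c1Cc1ccc(OCc2ccccc2)cc1
F3 | step 3 | {4-[4-(benzyloxy)benzyl]-3-methoxy-5-[(3-methoxyphenyl)ethynyl]phenoxy}triisopropylsilane | COc1cccc(C#Cc2cc(O[Si](C(C)C)(C(C)C)C(C)C)cc(OC)c2Cc2ccc(OCc3ccccc3)cc2)c1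
F4 | step 3 | 4-{2-methoxy-6-[2-(3-methoxyphenyl)ethyl]-4-(triisopropylsilyloxy)benzyl}phenol | COc1cccc(CCc2cc(O[Si](C(C)C)(C(C)C)C(C)C)cc(OC)c2Cc2ccc(O)cc2)c1
F5 | step 4 | 4-[4-(benzyloxy)benzyl]-3-methoxy-5-[2-(3-methoxybenzyl)-1,3-dithian-2-yl]phenol | COc1cc(O)cc(C2(Cc3cccc(OC)c3)SCCCS2)c1Cc1ccc(OCc2ccccc2)cc1
F6 | step 1 | (3-methoxybenzyl)magnesium chloride | COc1cccc(C[Mg]Cl)c1
F7 | step 1 | 1-(2,2-diethoxyethyl)-3-methoxybenzene | CCOC(Cc1cccc(OC)c1)OCC
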